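**Conventions and assumption.** Germacrane locants are used throughout: ring C1–C10, C1=C10 alkene, C4 bearing C15 (CH2OH), C6 the lactone carbinol, C7 bearing C11(=C13H2)–C12, C8 the acyloxy carbon, C14 the ester carbon on C10. Assumption: (2R)-2-methylbutanoic acid (26) is bought as the single enantiomer, and the C15 oxygen is carried as a tert-butyldiphenylsilyl ether because steps 13 and 15 are acidic. The same spatial arrangement at C7 is R in 25–30 and S in 31–32, because C6 gains an oxygen on lactonization.

## Analysis of the target

Target 32 is a ten-membered carbocycle (C1–C10) trans-fused at C6–C7 to an α-methylene-γ-butyrolactone (O–C6, C7, C11=C13, C12). It carries a C1=C10 alkene conjugated to the C14 methyl ester, a hydroxymethyl group (C15) on C4 and a (2R)-2-methylbutanoate on O8. The ring stereocentres are C4 (S), C6 (R), C7 (S) and C8 (R): H6 and H7 are anti, and in the open chain C11–C7–C8–C9 the C7 branch that becomes C6 and the C8 oxygen are syn. C4 is five bonds from C8 along the C9–C10–C1–C2–C3 arc, so it cannot be relayed to or from the C7/C8 pair in an open-chain precursor. Across C1=C10 the ring carbons C2 and C9 are cis (E by the sequence rule), which is the stable tiglate-type geometry of a 2-alkyl-2-enoate. The sensitive groups are the α-methylene lactone (a Michael and radical acceptor), the O8 ester with its epimerizable α-centre, and O8 itself, which is γ to both C12 and C14 and lactonizes onto either when free. The difficulty is the combination of a medium ring, a remote stereocentre and three carboxyl-level carbons (C12, C14, the acyl group) that must be told apart. The strategy rests on C5, a plain methylene between C4 and C6: a cis C5=C6 alkene is γ,δ to the C12 carboxyl, so vinyl groups on C4 and C7 can close the ring there and the acid can then add across it to give the C6–O bond.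

## Retrosynthetic reasoning

**32 ⇒ 31 (O15–Si).** The primary alcohol is unmasked last so that it cannot compete as a nucleophile for the C5=C6 alkene or accept an acyl group. The forward step is a fluoride desilylation that must spare the methylene lactone and both esters.

**31 ⇒ 30 (C6–O and C5–H).** Cutting the lactone C–O bond and removing the added hydrogen at C5 reveals a cis C5=C6 alkene and a free C12 acrylic acid. This is the only lactone disconnection that leaves C6 without an oxygen in the precursor, so no C6 carbinol has to be made or protected. The forward reaction must deliver oxygen to C6 (fused γ-lactone) rather than C5 (bridged δ-lactone) and set C6 trans to C7.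

**30 ⇒ 29 (C5=C6).** The ring is opened by metathesis at the alkene that the previous step consumed, giving two monosubstituted vinyl groups on C4 and C7. This site is chosen because ring closure then forms no stereocentre, and the other alkenes of 29 (acrylic acid, enoate) are electron-poor and more substituted. The forward reaction has to close a ten-membered ring against oligomerization.

**29 ⇒ 28 ⇒ 25 + 26 (C12 ester, O8–acyl).** The C12 acid is masked as a tert-butyl ester, which resists attack by the neighbouring hydroxyl and is removed by acid without touching the methyl ester or the O8 ester. The O8–acyl bond is cut to alcohol 25 and acid 26. Acylation is placed before any lactone exists, so O8 can never relactonize later.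

**25 ⇒ 19 + 23 (C7–C8).** This cut gives aldehyde 19 and the 2-(bromomethyl)pentadienoate 23, whose γ-carbon is C7 and already bears the vinyl group (C6) and the acrylate (C11–C13). One bond delivers both stereocentres of the syn pair and all of the carbons C5′/C6, C7, C11, C12 and C13. The forward reaction is a metal-mediated Barbier allylation (indium) under near-neutral aqueous conditions. C4 cannot influence it, so 25 is obtained only after a separation of diastereomers; this is the price of the disconnection.

**23 ⇒ 22 ⇒ 20 + 21.** The bromide comes from the Morita–Baylis–Hillman alcohol 22 by bromination with allylic transposition, and 22 from acrolein (20) and tert-butyl acrylate (21).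

**19 ⇒ 17 ⇒ 12 + 16; 16 ⇒ 13 + 14.** Aldehyde 19 is β,γ-unsaturated and doubly activated at C9, so it is unveiled immediately before use from a prenyl group by cleavage of the electron-rich trisubstituted alkene of 17. This can be done in the presence of the C4 vinyl group, which an allyl group would not allow. The C1=C10 bond is cut to aldehyde 12 and the prenylated stabilized ylide 16 (from 13 and 14), because a Wittig reaction of this type gives the required geometry.

**12 ⇒ 10 ⇒ 9 ⇒ 8 ⇒ 5 + 6; 5 ⇒ 1 + 2 (C3–C4).** C4 is the α-carbon of but-3-enoic acid (1), whose vinyl group is the future C5. The C3–C4 bond is made by auxiliary-controlled conjugate addition of imide 5 to acrylonitrile (6), which brings C3, C2 and C1 in one step as a nitrile. The nitrile survives reductive removal of auxiliary 2, cannot lactonize with the C15 alcohol, and is reduced to the C1 aldehyde afterwards.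

## Alternatives that were turned down

**Alternative 1:** The disconnection is C3–C4 of the carbocycle, with O–C1 of a ten-membered lactone as a temporary bond. In the forward key step the ester enolate of that lactone, whose alkoxy carbon C1 bears a C2=C3 vinyl group, is silylated and undergoes an Ireland–Claisen [3,3] shift. The ring oxygen is exchanged for C2–C3 and the product is the carbocyclic acid A1.
- For: the ring is first closed by lactonization, C4 is set in the pericyclic step, and C6, C7 and C8 are already fixed, so no uncorrelated diastereomer pair arises. On that point it is stronger than the chosen route.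
- Against: A1 is far from 32 in oxidation pattern. The alkene is C1=C2, C14 is a protected alcohol on an sp3 C10, C15 is an acid, the lactone lacks C13 and O8 is silylated.
- Against: the endgame needs reduction of the acid beside a lactone, a two-stage oxidation at C14, alkene migration into conjugation with geometry control, α-methylenation and an acyl exchange, at least eight steps.
- Against: the enolization must choose C4–H over the equally acidic C11–H of the butyrolactone, and the ketene acetal geometry and chair/boat preference in a ten-membered ring make the C4 outcome uncertain.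
- Comparison: the chosen route reaches 30 with every carbon at its final oxidation level and needs two steps after ring closure.

**Alternative 2:** The disconnection is C7–C11 plus a temporary C8–C11 bond. In the forward key step a rhodium carbene, generated from a diazomalonate esterified to O6, cyclopropanates the (E)-C7=C8 alkene and gives the cyclopropane-fused lactone A2.
- For: the addition is stereospecific, so C6 and the alkene geometry fix C7 and C8 together, and the malonate carbon later supplies the methylene group. On C6/C7/C8 control it is stronger than the chosen route.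
- Against: the key step closes only the lactone. The ten-membered ring still has to be made afterwards by a medium-ring sp2–sp3 coupling between C1 and C2.
- Against: O8 must be introduced by opening the cyclopropane at a secondary carbon with the weakly nucleophilic carboxylate of 26.
- Against: ester cleavage, decarboxylative methylenation and desilylation follow, five or more steps with the riskiest one still open, and C4 must be related to C6 separately.
- Comparison: the chosen strategy puts the medium-ring closure in a step that forms no stereocentre, at the cost of the built-in C7/C8 control.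

**Alternative 3:** The disconnection is C7–C8 inside the ring, with the lactone made first. In the forward key step a butenolide carrying a stannylmethyl group on C11 attacks the Lewis-acid-activated C8 aldehyde through C7, moving the double bond to C11=C13 and giving A3.
- For: one step closes the ring, forms C7 and C8 and reveals the methylene lactone, and only acylation and desilylation follow. It is as short after the key step as the chosen route and creates two stereocentres in the ring-closing event, which the chosen route does not.
- Against: both new centres must come out right inside a forming ten-membered ring, under control only from C6 and an unpredictable transition-state conformation.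
- Against: the aldehyde is of the same isomerization-prone type as 19 but must survive a strong Lewis acid next to an acid-labile allylstannane.
- Against: A3 has a free 8-hydroxyl beside the 6,12-lactone and γ to C14, the arrangement that relactonizes to the 8,12-isomer.
- Comparison: the chosen route acylates O8 (25 → 28) before any lactone exists and closes the ring by a reaction whose only demand is chemoselectivity.

Key step: step 14

## Route

Step 1
Reactants: 1 but-3-enoic acid; 2 (4S)-4-benzyl-1,3-oxazolidin-2-one
Product: 5 (4S)-4-benzyl-3-(but-3-enoyl)-1,3-oxazolidin-2-one, via but-3-enoic pivalic anhydride 3 (not isolated), via lithium oxazolidinide 4 (not isolated)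
Conditions: 1, t-BuCOCl, Et3N, THF, −20 °C; separately 2, n-BuLi, THF, −78 °C; combine, −78 → 0 °C
Reagents that add atoms: none
Why: Mixed-anhydride N-acylation of a lithiated oxazolidinone; the low temperature keeps the β,γ-alkene from moving into conjugation, and no stereocentre is formed.

Step 2
Reactants: 5 (4S)-4-benzyl-3-(but-3-enoyl)-1,3-oxazolidin-2-one; 6 acrylonitrile
Product: 8 (4S)-4-benzyl-3-[(2S)-2-(2-cyanoethyl)but-3-enoyl]-1,3-oxazolidin-2-one, via titanium dienolate 7 (not isolated)
Conditions: TiCl3(OiPr), iPr2NEt, CH2Cl2, 0 °C; then 6 (3 equiv), 0 °C → rt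
Reagents that add atoms: none
Why: Evans-type titanium-enolate Michael addition: soft enolization gives the chelated (Z)-dienolate 7, which reacts at its α-carbon (C4) on the face away from the benzyl group, the same sense as auxiliary-controlled alkylation, so C4 is set as S. The nitrile supplies C3, C2 and C1 and is inert in step 3.

Step 3
Reactants: 8 (4S)-4-benzyl-3-[(2S)-2-(2-cyanoethyl)but-3-enoyl]-1,3-oxazolidin-2-one
Product: 9 (4S)-4-(hydroxymethyl)hex-5-enenitrile
Conditions: LiBH4, MeOH (1 equiv), Et2O, 0 °C
Reagents that add atoms: none
Why: Reductive cleavage of the N-acyl oxazolidinone gives the C15 alcohol and returns 2; the nitrile and the vinyl group are untouched and C4 is no longer α to a carbonyl.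

Step 4
Reactants: 9 (4S)-4-(hydroxymethyl)hex-5-enenitrile
Product: 10 (4S)-4-{[tert-butyl(diphenyl)silyl]oxymethyl}hex-5-enenitrile
Conditions: t-BuPh2SiCl, imidazole, DMF, rt
Reagents that add atoms: tert-butyl(chloro)diphenylsilane, CC(C)(C)[Si](Cl)(c1ccccc1)c1ccccc1
Why: Standard silylation of a primary alcohol; this silyl ether is chosen because it must survive trifluoroacetic acid in step 13 and a hot triflate-catalysed reaction in step 15.

Step 5
Reactants: 10 (4S)-4-{[tert-butyl(diphenyl)silyl]oxymethyl}hex-5-enenitrile
Product: 12 (4S)-4-{[tert-butyl(diphenyl)silyl]oxymethyl}hex-5-enal, via N-aluminio aldimine 11 (not isolated)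
Conditions: iBu2AlH (1.2 equiv), CH2Cl2, −78 °C; then aq. potassium sodium tartrate, pH 5 buffer, rt
Reagents that add atoms: water, O
Why: Partial reduction of a nitrile stops at the N-aluminio imine 11, which is hydrolysed to the C1 aldehyde on work-up; the stereocentre is γ to the aldehyde and cannot epimerize.

Step 6
Reactants: 13 methyl (triphenylphosphoranylidene)acetate; 14 1-bromo-3-methylbut-2-ene
Product: 16 methyl 5-methyl-2-(triphenylphosphoranylidene)hex-4-enoate, via phosphonium bromide 15 (not isolated)
Conditions: CHCl3, reflux; then aq. NaOH, CH2Cl2, 0 °C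
Reagents that add atoms: none
Why: C-Alkylation of a stabilized ylide by an allylic bromide, then deprotonation of the phosphonium salt; the prenyl group is a masked C9–C8 formylmethyl unit.

Step 7
Reactants: 12 (4S)-4-{[tert-butyl(diphenyl)silyl]oxymethyl}hex-5-enal; 16 methyl 5-methyl-2-(triphenylphosphoranylidene)hex-4-enoate
Product: 17 methyl (2E,6S)-6-{[tert-butyl(diphenyl)silyl]oxymethyl}-2-(3-methylbut-2-en-1-yl)octa-2,7-dienoate
Conditions: toluene, 80 °C
Reagents that add atoms: none
Why: Wittig olefination with an α-substituted ester-stabilized ylide gives the trisubstituted enoate with C2 trans to the ester (E), which is the ring-cis C1=C10 geometry of the target.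

Step 8
Reactants: 17 methyl (2E,6S)-6-{[tert-butyl(diphenyl)silyl]oxymethyl}-2-(3-methylbut-2-en-1-yl)octa-2,7-dienoate
Product: 19 methyl (2E,6S)-6-{[tert-butyl(diphenyl)silyl]oxymethyl}-2-(2-oxoethyl)octa-2,7-dienoate, via secondary ozonide 18 (not isolated)
Conditions: O3 (1.0 equiv, titrated solution), CH2Cl2, −78 °C; then PPh3, −78 °C → rt
Reagents that add atoms: ozone, [O-][O+]=O
Why: Chemoselective ozonolysis: electrophilic ozone attacks the electron-rich trisubstituted prenyl alkene much faster than the monosubstituted C4 vinyl group or the ester-conjugated C1=C10 alkene, as in the known selective cleavage of the isopropylidene group of citronellene-type dienes. The phosphine work-up is neutral, so the β,γ-unsaturated aldehyde 19 should not isomerize; it is used at once without chromatography.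

Step 9
Reactants: 20 acrolein; 21 tert-butyl acrylate
Product: 22 tert-butyl 3-hydroxy-2-methylidenepent-4-enoate (racemic)
Conditions: DABCO (0.5 equiv), 21 (3 equiv), 1,4-dioxane/H2O, 0 °C → rt, slow addition of 20
Reagents that add atoms: none
Why: Morita–Baylis–Hillman reaction: the amine–acrylate zwitterion adds to the aldehyde carbonyl of acrolein, and slow addition to excess acrylate limits acrolein self-condensation. The racemic carbinol centre is erased in step 10.

Step 10
Reactants: 22 tert-butyl 3-hydroxy-2-methylidenepent-4-enoate
Product: 23 tert-butyl (2Z)-2-(bromomethyl)penta-2,4-dienoate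
Conditions: NBS, Me2S, CH2Cl2, 0 °C → rt
Reagents that add atoms: N-bromosuccinimide, O=C1CCC(=O)N1Br
Why: Bromination of a Morita–Baylis–Hillman alcohol with allylic transposition (SN2′ attack of bromide on the acrylate CH2 of the alkoxysulfonium ion) gives the conjugated dienoate with CH2Br cis to the vinyl group, the preferred geometry for esters.

Step 11
Reactants: 19 methyl (2E,6S)-6-{[tert-butyl(diphenyl)silyl]oxymethyl}-2-(2-oxoethyl)octa-2,7-dienoate; 23 tert-butyl (2Z)-2-(bromomethyl)penta-2,4-dienoate
Product: 25 methyl (2E,6S)-2-[(2R,3R)-4-(tert-butoxycarbonyl)-3-ethenyl-2-hydroxypent-4-en-1-yl]-6-{[tert-butyl(diphenyl)silyl]oxymethyl}octa-2,7-dienoate, via allylindium dibromide 24 (not isolated)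
Conditions: indium powder, THF/H2O (2:1), rt; preparative HPLC
Reagents that add atoms: none
Why: Barbier-type indium allylation: allylindium 24 adds through its γ-carbon (C7) in a six-membered chair transition state, and the Z geometry of 23 places the vinyl group axial so that the syn C7/C8 pair results; the near-neutral aqueous medium is tolerated by the sensitive aldehyde and both esters. C4 is too remote to bias the aldehyde faces, so 25 is expected with about an equal amount of its (7S,8S) syn isomer, to be separated by HPLC and identified by Mosher analysis at C8. The tert-butyl ester at C12 and prompt acylation hold back lactonization of the new hydroxyl onto C12 or C14.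

Step 12
Reactants: 25 methyl (2E,6S)-2-[(2R,3R)-4-(tert-butoxycarbonyl)-3-ethenyl-2-hydroxypent-4-en-1-yl]-6-{[tert-butyl(diphenyl)silyl]oxymethyl}octa-2,7-dienoate; 26 (2R)-2-methylbutanoic acid
Product: 28 (2R)-2-methylbutanoate ester of 25 at O8, via O-acylisourea 27 (not isolated)
Conditions: DIC, DMAP (0.2 equiv), CH2Cl2, 0 °C → rt
Reagents that add atoms: none
Why: Steglich esterification of the hindered C8 alcohol through O-acylisourea 27 and the acylpyridinium ion; a simple α-alkyl alkanoic acid is not prone to epimerization here, and acylation removes the hydroxyl that could lactonize.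

Step 13
Reactants: 28 (2R)-2-methylbutanoate ester of 25 at O8
Product: 29 (3R,4R,6E,10S)-10-{[tert-butyl(diphenyl)silyl]oxymethyl}-3-ethenyl-6-(methoxycarbonyl)-2-methylidene-4-{[(2R)-2-methylbutanoyl]oxy}dodeca-6,11-dienoic acid
Conditions: CF3CO2H/CH2Cl2 (1:4), 0 °C → rt
Reagents that add atoms: none
Why: Acidolysis of the tert-butyl ester frees the C12 acid while the methyl ester, the O8 ester and the silyl ether persist; monosubstituted alkenes do not add trifluoroacetic acid on this time scale.

Step 14
Reactants: 29 (3R,4R,6E,10S)-10-{[tert-butyl(diphenyl)silyl]oxymethyl}-3-ethenyl-6-(methoxycarbonyl)-2-methylidene-4-{[(2R)-2-methylbutanoyl]oxy}dodeca-6,11-dienoic acid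
Product: 30 (4S,7R,8R)-cyclodeca-1(10),5-diene acrylic acid: the C1–C10 ring with cis C5=C6 and ring-cis C1=C10 alkenes, C11(=C13H2)–C12O2H on C7, the (2R)-2-methylbutanoate on O8, CO2Me on C10 and CH2OSiPh2t-Bu on C4
Conditions: second-generation Hoveyda–Grubbs catalyst (10 mol %), 1,4-benzoquinone (20 mol %), toluene (1 mM), 80 °C, slow addition of 29
Reagents that add atoms: none
Why: Ring-closing metathesis: the ruthenium benzylidene exchanges onto one of the two monosubstituted vinyl groups, the resulting alkylidene undergoes [2+2] cycloaddition with the other vinyl group, and cycloreversion of the ruthenacyclobutane releases 30 with ethene as the only by-product. The closest known reaction type is metathesis closure of two terminal alkenes to a ten-membered cis-cycloalkene. The ring closed is the ten-membered carbocycle C1–C10, by joining C5 to C6, and no stereocentre is created. Chemoselectivity is needed and the substrate secures it: the acrylic acid alkene (1,1-disubstituted, electron-poor) and the C1=C10 enoate (trisubstituted, electron-poor) react with ruthenium alkylidenes far more slowly than the vinyl groups. Cyclization must beat oligomerization, which high dilution and the existing cis C1=C10 alkene, a turn element in the chain, favour; the product is a cis,cis-cyclodeca-1,6-diene, a medium ring of unusually low strain. The new alkene must be cis, which a ten-membered ring already holding one cis alkene enforces. Benzoquinone is added to suppress ruthenium hydride migration through the doubly allylic C7–H.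

Step 15
Reactants: 30 (4S,7R,8R)-cyclodeca-1(10),5-diene acrylic acid
Product: 31 15-O-tert-butyldiphenylsilyl ether of the target: methyl (4S,6R,7S,8R)-8-{[(2R)-2-methylbutanoyl]oxy}germacra-1(10),11(13)-dien-12,6-olid-14-oate silylated at O15
Conditions: AgOTf (10 mol %), ClCH2CH2Cl, 80 °C
Reagents that add atoms: none
Why: Silver triflate-catalysed intramolecular hydro-acyloxylation of an unactivated alkene by a γ,δ-unsaturated acid: the carboxyl oxygen adds to C6 (5-exo, fused γ-lactone) rather than C5 (bridged δ-lactone) and a proton goes to C5. C6 is set by the ring: with C7–H near the alkene plane (allylic strain) the acrylic acid sits on the face opposite C8, so oxygen attacks C6 anti to C8 and the trans-fused lactone (6R), also the more stable fusion, should result.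

Step 16
Reactants: 31 15-O-tert-butyldiphenylsilyl ether of the target
Product: 32 methyl (4S,6R,7S,8R)-15-hydroxy-8-{[(2R)-2-methylbutanoyl]oxy}germacra-1(10),11(13)-dien-12,6-olid-14-oate (CNP0141952.4)
Conditions: HF·pyridine, pyridine/THF, 0 °C → rt
Reagents that add atoms: none
Why: Fluoride cleavage of the silyl ether under buffered acidic conditions, which spare the α-methylene lactone, both esters and the acyl stereocentre.

## Compound list

1 | but-3-enoic acid | C=CCC(=O)O | starting material
2 | (4S)-4-benzyl-1,3-oxazolidin-2-one | O=C1N[C@@H](Cc2ccccc2)CO1 | starting material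
3 | but-3-enoic pivalic anhydride | C=CCC(=O)OC(=O)C(C)(C)C | intermediate
4 | lithium (4S)-4-benzyl-2-oxo-1,3-oxazolidin-3-ide | [Li+].O=C1[N-][C@@H](Cc2ccccc2)CO1 | intermediate
5 | (4S)-4-benzyl-3-(but-3-enoyl)-1,3-oxazolidin-2-one | C=CCC(=O)N1[C@@H](Cc2ccccc2)COC1=O | intermediate
6 | acrylonitrile | C=CC#N | starting material
7 | dichloro(isopropoxy)titanium (Z)-dienolate of 5 | C=C/C=C(\O[Ti](Cl)(Cl)OC(C)C)N1[C@@H](Cc2ccccc2)COC1=O | intermediate
8 | (4S)-4-benzyl-3-[(2S)-2-(2-cyanoethyl)but-3-enoyl]-1,3-oxazolidin-2-one | C=C[C@H](CCC#N)C(=O)N1[C@@H](Cc2ccccc2)COC1=O | intermediate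
9 | (4S)-4-(hydroxymethyl)hex-5-enenitrile | C=C[C@H](CCC#N)CO | intermediate
10 | (4S)-4-{[tert-butyl(diphenyl)silyl]oxymethyl}hex-5-enenitrile | C=C[C@H](CCC#N)CO[Si](c1ccccc1)(c1ccccc1)C(C)(C)C | intermediate
11 | N-(diisobutylaluminio) aldimine of 10 | C=C[C@H](CCC=N[Al](CC(C)C)CC(C)C)CO[Si](c1ccccc1)(c1ccccc1)C(C)(C)C | intermediate
12 | (4S)-4-{[tert-butyl(diphenyl)silyl]oxymethyl}hex-5-enal | C=C[C@H](CCC=O)CO[Si](c1ccccc1)(c1ccccc1)C(C)(C)C | intermediate
13 | methyl (triphenylphosphoranylidene)acetate | COC(=O)C=P(c1ccccc1)(c1ccccc1)c1ccccc1 | starting material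
14 | 1-bromo-3-methylbut-2-ene (prenyl bromide) | CC(C)=CCBr | starting material
15 | (1-methoxy-5-methyl-1-oxohex-4-en-2-yl)triphenylphosphonium bromide | COC(=O)C(CC=C(C)C)[P+](c1ccccc1)(c1ccccc1)c1ccccc1.[Br-] | intermediate
16 | methyl 5-methyl-2-(triphenylphosphoranylidene)hex-4-enoate | COC(=O)C(CC=C(C)C)=P(c1ccccc1)(c1ccccc1)c1ccccc1 | intermediate
17 | methyl (2E,6S)-6-{[tert-butyl(diphenyl)silyl]oxymethyl}-2-(3-methylbut-2-en-1-yl)octa-2,7-dienoate | CC(C)=CC/C(C(=O)OC)=C\CC[C@@H](C=C)CO[Si](c1ccccc1)(c1ccccc1)C(C)(C)C | intermediate
18 | secondary ozonide (1,2,4-trioxolane) of the prenyl alkene of 17 | CC1(C)OOC(C/C(C(=O)OC)=C\CC[C@@H](C=C)CO[Si](c2ccccc2)(c2ccccc2)C(C)(C)C)O1 | intermediate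
19 | methyl (2E,6S)-6-{[tert-butyl(diphenyl)silyl]oxymethyl}-2-(2-oxoethyl)octa-2,7-dienoate | O=CC/C(C(=O)OC)=C\CC[C@@H](C=C)CO[Si](c1ccccc1)(c1ccccc1)C(C)(C)C | intermediate
20 | acrolein | C=CC=O | starting material
21 | tert-butyl acrylate | C=CC(=O)OC(C)(C)C | starting material
22 | tert-butyl 3-hydroxy-2-methylidenepent-4-enoate (racemic) | C=CC(O)C(=C)C(=O)OC(C)(C)C | intermediate
23 | tert-butyl (2Z)-2-(bromomethyl)penta-2,4-dienoate | C=C/C=C(\CBr)C(=O)OC(C)(C)C | intermediate
24 | allylindium dibromide from 23, tert-butyl (2Z)-2-[(dibromoindiganyl)methyl]penta-2,4-dienoate | C=C/C=C(\C[In](Br)Br)C(=O)OC(C)(C)C | intermediate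
25 | methyl (2E,6S)-2-[(2R,3R)-4-(tert-butoxycarbonyl)-3-ethenyl-2-hydroxypent-4-en-1-yl]-6-{[tert-butyl(diphenyl)silyl]oxymethyl}octa-2,7-dienoate (7R,8R) | CC(C)(C)OC(=O)C(=C)[C@@H](C=C)[C@H](O)C/C(C(=O)OC)=C\CC[C@@H](C=C)CO[Si](c1ccccc1)(c1ccccc1)C(C)(C)C | intermediate
26 | (2R)-2-methylbutanoic acid | CC[C@@H](C)C(=O)O | starting material
27 | O-acylisourea from 26 and N,N'-diisopropylcarbodiimide | CC[C@@H](C)C(=O)OC(=NC(C)C)NC(C)C | intermediate
28 | (2R)-2-methylbutanoate ester of 25 at O8 (tert-butyl C12 ester, methyl C14 ester) | CC(C)(C)OC(=O)C(=C)[C@@H](C=C)[C@H](OC(=O)[C@H](C)CC)C/C(C(=O)OC)=C\CC[C@@H](C=C)CO[Si](c1ccccc1)(c1ccccc1)C(C)(C)C | intermediate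
29 | (3R,4R,6E,10S)-10-{[tert-butyl(diphenyl)silyl]oxymethyl}-3-ethenyl-6-(methoxycarbonyl)-2-methylidene-4-{[(2R)-2-methylbutanoyl]oxy}dodeca-6,11-dienoic acid (seco acid) | OC(=O)C(=C)[C@@H](C=C)[C@H](OC(=O)[C@H](C)CC)C/C(C(=O)OC)=C\CC[C@@H](C=C)CO[Si](c1ccccc1)(c1ccccc1)C(C)(C)C | intermediate
30 | (4S,7R,8R)-cyclodeca-1(10),5-diene acrylic acid (5Z; C2 and C9 cis across C1=C10) | OC(=O)C(=C)[C@H]1/C=C\[C@@H](CO[Si](c2ccccc2)(c2ccccc2)C(C)(C)C)CC/C=C(/C(=O)OC)C[C@H]1OC(=O)[C@H](C)CC | intermediate
31 | 15-O-tert-butyldiphenylsilyl ether of the target (4S,6R,7S,8R) | C=C1C(=O)O[C@@H]2C[C@@H](CO[Si](c3ccccc3)(c3ccccc3)C(C)(C)C)CC/C=C(/C(=O)OC)C[C@@H](OC(=O)[C@H](C)CC)[C@@H]12 | intermediate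
32 | methyl (4S,6R,7S,8R)-15-hydroxy-8-{[(2R)-2-methylbutanoyl]oxy}germacra-1(10),11(13)-dien-12,6-olid-14-oate | C=C1C(=O)O[C@@H]2C[C@@H](CO)CC/C=C(/C(=O)OC)C[C@@H](OC(=O)[C@H](C)CC)[C@@H]12 | target

## Step count and least certain steps

Total: 16 steps. Longest linear sequence: 13 steps (steps 1–5, 7, 8, 11–16, from but-3-enoic acid).

**Step 14 (key step).** The most likely failure is intermolecular metathesis to dimers and oligomers outrunning closure of the medium ring. It would be made worse if the alkylidene formed at C6 is held as a chelate by the neighbouring C12 carboxyl group. Hydride-induced alkene migration through the doubly allylic C7–H is a second risk. The fallback closes the ring before the acid is freed. Setting out from 28, the same metathesis on the less coordinating tert-butyl ester would give the ring-closed tert-butyl ester F1, and acidolysis of F1 (CF3CO2H/CH2Cl2) would return to the route at 30.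

**Step 15.** Protonation of a 1,2-disubstituted alkene with no electronic bias is slow and unselective. The likely failures are loss of regiocontrol (oxygen adding to C5 to give the bridged δ-lactone), cation chemistry in the ten-membered ring (transannular hydride shift, capture by the O8 ester carbonyl) and acid-promoted loss of the silyl group. The fallback is halolactonization followed by reduction. Setting out from 30, I2/NaHCO3 in MeCN at 0 °C should give, by kinetic 5-exo anti addition, the 5-iodo lactone F2. Removal of the carbon–iodine bond with Bu3SnH/AIBN would return to the route at 31. The stannane is used concentrated and in excess so that the C5 radical is reduced before it can add across the ring to C1.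

**Step 11.** The most likely failure is the absence of facial control from the remote C4 centre together with poor separability of the two syn adducts, which differ only in the relation of centres five bonds apart. Isomerization of aldehyde 19 into conjugation and lactonization of the free 8-hydroxyl are further risks. The fallback moves the separation to the ring stage. Setting out from 19, the allylation mixture of 25 and its (7S,8S) syn isomer F3 is not separated. It is acylated as in step 12 (28 with the diastereomeric ester F4), deprotected as in step 13 (29 with the diastereomeric acid F5) and cyclized as in step 14 (30 with the ring diastereomer F6). Compounds 30 and F6 differ in the relative configuration of ring stereocentres and should separate by ordinary chromatography, so the route is rejoined at 30.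

**Step 8.** The most likely failure is over-oxidation at the C4 vinyl group if ozone is not dosed exactly, or isomerization of the product during work-up. The fallback is a two-stage cleavage. Setting out from 17, mCPBA (1 equiv, NaHCO3, CH2Cl2, 0 °C) should epoxidize only the trisubstituted alkene to give the epoxide F7. Cleavage of F7 with H5IO6 in THF/H2O at 0 °C would return to the route at 19.

**Step 2.** The most likely failure is loss of regiocontrol in the dienolate (γ-attack, or isomerization of 5 to the conjugated crotonyl imide) and polymerization of the acceptor. The fallback is an alkylation in place of the conjugate addition. 3-{[tert-Butyl(dimethyl)silyl]oxy}propan-1-ol is converted with Tf2O/2,6-lutidine into the triflate F8. Setting out from 5, the sodium dienolate (NaN(SiMe3)2, THF, −78 °C) is alkylated with F8 to give the α-alkylated imide F9 with the same facial sense. LiBH4 gives the alcohol F10, silylation as in step 4 gives the bis-silyl ether F11, and PPTS in MeOH removes the primary tert-butyldimethylsilyl group to give the alcohol F12. Dess–Martin oxidation of F12 returns to the route at 12.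

## Further compounds

F1 | step 14 | tert-butyl ester of 30 (ring-closed tert-butyl ester) | CC(C)(C)OC(=O)C(=C)[C@H]1/C=C\[C@@H](CO[Si](c2ccccc2)(c2ccccc2)C(C)(C)C)CC/C=C(/C(=O)OC)C[C@H]1OC(=O)[C@H](C)CC
F2 | step 15 | (5S)-5-iodo derivative of 31 (iodine anti to O6) | C=C1C(=O)O[C@@H]2[C@@H](I)[C@@H](CO[Si](c3ccccc3)(c3ccccc3)C(C)(C)C)CC/C=C(/C(=O)OC)C[C@@H](OC(=O)[C@H](C)CC)[C@@H]12
F3 | step 11 | (7S,8S) syn diastereomer of 25 | CC(C)(C)OC(=O)C(=C)[C@H](C=C)[C@@H](O)C/C(C(=O)OC)=C\CC[C@@H](C=C)CO[Si](c1ccccc1)(c1ccccc1)C(C)(C)C
F4 | step 11 | (7S,8S) diastereomer of 28 | CC(C)(C)OC(=O)C(=C)[C@H](C=C)[C@@H](OC(=O)[C@H](C)CC)C/C(C(=O)OC)=C\CC[C@@H](C=C)CO[Si](c1ccccc1)(c1ccccc1)C(C)(C)C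
F5 | step 11 | (7S,8S) diastereomer of 29 | OC(=O)C(=C)[C@H](C=C)[C@@H](OC(=O)[C@H](C)CC)C/C(C(=O)OC)=C\CC[C@@H](C=C)CO[Si](c1ccccc1)(c1ccccc1)C(C)(C)C
F6 | step 11 | (7S,8S) diastereomer of 30 | OC(=O)C(=C)[C@@H]1/C=C\[C@@H](CO[Si](c2ccccc2)(c2ccccc2)C(C)(C)C)CC/C=C(/C(=O)OC)C[C@@H]1OC(=O)[C@H](C)CC
F7 | step 8 | epoxide of the prenyl alkene of 17 (both epimers at the epoxide carbon) | CC1(C)OC1C/C(C(=O)OC)=C\CC[C@@H](C=C)CO[Si](c1ccccc1)(c1ccccc1)C(C)(C)C
F8 | step 2 | 3-{[tert-butyl(dimethyl)silyl]oxy}propyl trifluoromethanesulfonate | CC(C)(C)[Si](C)(C)OCCCOS(=O)(=O)C(F)(F)F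
F9 | step 2 | (4S)-4-benzyl-3-[(2S)-5-{[tert-butyl(dimethyl)silyl]oxy}-2-ethenylpentanoyl]-1,3-oxazolidin-2-one | C=C[C@H](CCCO[Si](C)(C)C(C)(C)C)C(=O)N1[C@@H](Cc2ccccc2)COC1=O
F10 | step 2 | (2S)-5-{[tert-butyl(dimethyl)silyl]oxy}-2-ethenylpentan-1-ol | C=C[C@H](CCCO[Si](C)(C)C(C)(C)C)CO
F11 | step 2 | (2S)-5-{[tert-butyl(dimethyl)silyl]oxy}-2-ethenylpentyl tert-butyldiphenylsilyl ether | C=C[C@H](CCCO[Si](C)(C)C(C)(C)C)CO[Si](c1ccccc1)(c1ccccc1)C(C)(C)C
F12 | step 2 | (4S)-4-{[tert-butyl(diphenyl)silyl]oxymethyl}hex-5-en-1-ol | C=C[C@H](CCCO)CO[Si](c1ccccc1)(c1ccccc1)C(C)(C)C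
A1 | alternative 1 | carbocyclic C15 acid with cis C1=C2 alkene, saturated 6,12-lactone, 8-O-silyl and 14-O-(4-methoxybenzyl) groups | OC(=O)[C@H]1C/C=C\[C@@H](COCc3ccc(OC)cc3)C[C@@H](O[Si](C)(C)C(C)(C)C)[C@H]2CC(=O)O[C@@H]2C1
A2 | alternative 2 | cyclopropane-fused γ-lactone tert-butyl ester with the C1 vinyl iodide | CC(C)(C)OC(=O)[C@]12C(=O)O[C@H](C[C@H](C=C)CO[Si](C)(C)C(C)(C)C)[C@H]1[C@@H]2C/C(C(=O)OC)=C\I
A3 | alternative 3 | 8-hydroxy 15-O-tert-butyldimethylsilyl ten-membered α-methylene lactone | C=C1C(=O)O[C@@H]2C[C@@H](CO[Si](C)(C)C(C)(C)C)CC/C=C(/C(=O)OC)C[C@@H](O)[C@@H]12
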